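**Plan**

1. The target is the (2S)-7-hydroxyflavan whose ring B carries 3',4'-hydroxyls and 2',5'-prenyl groups; C2 is the only stereocentre.
2. Cuts: first the two prenyl C=C bonds (back to allyl groups, cross-metathesis). Then C2–C3 and O1–C8a of the pyran ring together, which leaves a ring B aldehyde (C2 and O1 as its C=O) and 4-vinylphenol (ring A with C4 and C3). Last, the two aryl–allyl bonds (back to O-allyl ethers, double Claisen).
3. Enabling feature: the C7 hydroxyl of ring A is para to C4a, so ring A with its C4=C3 vinyl group is a vinylogous phenol. C3 is nucleophilic, and in the para-quinone methide left by its attack C8a (meta to the C7 oxygen) is electrophilic, so one aldehyde C=O can add across C3 and C8a while ring A rearomatises.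
4. Forward: ring B aldehyde first (steps 1–3), ring A as bought (step 4), pyran ring C closed last between them (step 5), then the prenyl groups (step 6) and the free catechol (step 7).
5. Stereochemistry: C2 is set in step 5 by a chiral Brønsted acid catalyst and is not touched afterwards.

Key step: step 5

Remark: the target SMILES corresponds to 2S; the acid of step 5 is used as whichever enantiomer delivers 2S, and allyl groups stand in for prenyl groups until after the acid step because prenyl alkenes would not survive it.

**Route**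

Step 1
Reactants: 1 3,4-dihydroxybenzaldehyde; 2 allyl bromide
Product: 3 3,4-bis(allyloxy)benzaldehyde
Conditions: allyl bromide (2.5 equiv), K2CO3, DMF, 60 °C
Reagents that add atoms: allyl bromide, C=CCBr
Why: Williamson ether synthesis, in which both phenoxides of 1 are alkylated by the primary allylic bromide in an SN2 reaction.

Step 2
Reactants: 3 3,4-bis(allyloxy)benzaldehyde
Product: 5 2,5-diallyl-3,4-dihydroxybenzaldehyde, via mono-rearranged phenol 4 (not isolated)
Conditions: N,N-diethylaniline, 200 °C, sealed tube, argon
Reagents that add atoms: none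
Why: Double aromatic Claisen rearrangement, in which each allyl ether shifts [3,3] to its only free ortho carbon (O3 to C2, O4 to C5) and tautomerisation restores the phenols.

Step 3
Reactants: 5 2,5-diallyl-3,4-dihydroxybenzaldehyde; 6 acetic anhydride
Product: 7 3,4-diacetoxy-2,5-diallylbenzaldehyde
Conditions: Ac2O, pyridine, DMAP (cat.), CH2Cl2, 0 °C to rt
Reagents that add atoms: acetic anhydride, CC(=O)OC(C)=O
Why: DMAP-catalysed acetylation (nucleophilic acyl substitution) should cap the catechol as the electron-poor, acid-stable diacetate that the key step needs.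

Step 4
Reactants: 8 4-acetoxystyrene
Product: 9 4-vinylphenol
Conditions: K2CO3 (cat.), MeOH, 0 °C; AcOH quench; cold CH2Cl2 solution used at once
Reagents that add atoms: none
Why: Base-catalysed transesterification (Zemplén-type methanolysis) of the aryl acetate should free the phenol under conditions too mild to polymerise the styrene.

Step 5
Reactants: 7 3,4-diacetoxy-2,5-diallylbenzaldehyde; 9 4-vinylphenol
Product: 12 (2S)-2-(3,4-diacetoxy-2,5-diallylphenyl)chroman-7-ol, via quinone methide carbinol 10 (not isolated), via dearomatised cycloadduct 11 (not isolated)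
Conditions: imidodiphosphorimidate acid [3,3'-Ar2-BINOL-P(=NTf)]2NH, Ar = 3,5-(CF3)2C6H3 (5 mol%, enantiomer chosen for the 2S configuration of 12), 5 Å molecular sieves, CH2Cl2, −40 °C, slow addition of 9 (1.3 equiv)
Reagents that add atoms: none
Why: Proposed new method: the chiral acid activates the aldehyde of 7 by hydrogen bonding and the vinyl terminus (C3) of the vinylogous phenol 9 attacks the carbonyl carbon in a Prins-type step, which forms C2–C3 and the protonated para-quinone methide of 10. The C2 oxygen then adds to ring carbon C8a, ortho to the methide and beta to the C7 carbonyl, in a 6-exo-trig conjugate addition that closes the pyran ring, and the isotoluene 11 rearomatises by an acid-mediated proton shift from C8a to C4. The closest known types are the Brønsted-acid-catalysed asymmetric oxa-Diels–Alder reaction of simple dienes with aromatic aldehydes and the Prins reaction of styrenes; the use of a styrene C=C together with one ring C=C as the four-carbon partner is that of the Wagner-Jauregg reaction. C2, the only new stereocentre that persists, is set in the C–C bond-forming event by the confined chiral counter-anion, which blocks one face of the bound aldehyde; the C8a centre of 11 is lost on aromatisation. The step needs closure at C8a and not at C4, and 1:1 coupling without cationic side reactions: closures at C4 (oxetane, dioxane, benzylic ethers) stay reversible through ionisation of a para-hydroxybenzylic C–O bond whereas closure at C8a is sealed by rearomatisation, the diacetate makes the aldehyde more electrophilic and the C2–O bond of 12 non-ionisable, and allyl groups (not prenyl) keep the side chains inert to the acid.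

Step 6
Reactants: 12 (2S)-2-(3,4-diacetoxy-2,5-diallylphenyl)chroman-7-ol; 13 2-methyl-2-butene
Product: 14 (2S)-2-[3,4-diacetoxy-2,5-bis(3-methylbut-2-enyl)phenyl]chroman-7-ol
Conditions: second-generation Grubbs catalyst (5 mol%), 2-methyl-2-butene (excess), CH2Cl2, 40 °C
Reagents that add atoms: 2-methyl-2-butene, CC=C(C)C
Why: Olefin cross-metathesis should exchange both terminal allyl alkenes with excess 2-methyl-2-butene to the trisubstituted prenyl groups with loss of propene, leaving the acetates, the free phenol and C2 untouched.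

Step 7
Reactants: 14 (2S)-2-[3,4-diacetoxy-2,5-bis(3-methylbut-2-enyl)phenyl]chroman-7-ol
Product: 15 Kazinol A, (2S)-2-[3,4-dihydroxy-2,5-bis(3-methylbut-2-enyl)phenyl]chroman-7-ol
Conditions: K2CO3 (cat.), degassed MeOH, 0 °C, argon; aq. NH4Cl
Reagents that add atoms: none
Why: Base-catalysed transesterification of the two aryl acetates should liberate the catechol without acid, which would cyclise the ortho-prenyl phenols, and without touching C2.

**Compound list**

1 | 3,4-dihydroxybenzaldehyde | O=Cc1ccc(O)c(O)c1 | starting material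
2 | allyl bromide | C=CCBr | starting material
3 | 3,4-bis(allyloxy)benzaldehyde | C=CCOc1ccc(C=O)cc1OCC=C | intermediate
4 | 2-allyl-4-(allyloxy)-3-hydroxybenzaldehyde (mono-rearranged phenol, not isolated) | C=CCOc1ccc(C=O)c(CC=C)c1O | intermediate
5 | 2,5-diallyl-3,4-dihydroxybenzaldehyde | C=CCc1cc(C=O)c(CC=C)c(O)c1O | intermediate
6 | acetic anhydride | CC(=O)OC(C)=O | starting material
7 | 3,4-diacetoxy-2,5-diallylbenzaldehyde | C=CCc1cc(C=O)c(CC=C)c(OC(C)=O)c1OC(C)=O | intermediate
8 | 4-acetoxystyrene | C=Cc1ccc(OC(C)=O)cc1 | starting material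
9 | 4-vinylphenol | C=Cc1ccc(O)cc1 | intermediate
10 | (S)-4-[3-(3,4-diacetoxy-2,5-diallylphenyl)-3-hydroxypropylidene]cyclohexa-2,5-dien-1-one (quinone methide carbinol, not isolated) | C=CCc1cc([C@@H](O)CC=C2C=CC(=O)C=C2)c(CC=C)c(OC(C)=O)c1OC(C)=O | intermediate
11 | (2S)-2-(3,4-diacetoxy-2,5-diallylphenyl)-3,8a-dihydro-2H-chromen-7-ol (dearomatised cycloadduct, either epimer at C8a, not isolated) | C=CCc1cc([C@@H]2CC=C3C=CC(O)=CC3O2)c(CC=C)c(OC(C)=O)c1OC(C)=O | intermediate
12 | (2S)-2-(3,4-diacetoxy-2,5-diallylphenyl)chroman-7-ol | C=CCc1cc([C@@H]2CCc3ccc(O)cc3O2)c(CC=C)c(OC(C)=O)c1OC(C)=O | intermediate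
13 | 2-methyl-2-butene | CC=C(C)C | starting material
14 | (2S)-2-[3,4-diacetoxy-2,5-bis(3-methylbut-2-enyl)phenyl]chroman-7-ol | CC(C)=CCc1cc([C@@H]2CCc3ccc(O)cc3O2)c(CC=C(C)C)c(OC(C)=O)c1OC(C)=O | intermediate
15 | Kazinol A, (2S)-2-[3,4-dihydroxy-2,5-bis(3-methylbut-2-enyl)phenyl]chroman-7-ol | CC(C)=CCc1cc([C@@H]2CCc3ccc(O)cc3O2)c(CC=C(C)C)c(O)c1O | target

**Count**

Total step count: 7. Longest linear sequence: 6 steps (1, 2, 3, 5, 6, 7).

**Steps most likely to fail**

Step 5 (Proposed new method). What may go wrong: acid-induced self-oligomerisation of the vinylphenol, capture of the benzylic cation at C4 without funnelling into ring closure at C8a, or weak facial control at C2. The fallback uses known chemistry, sets out from 5 and comes back to the route at 15.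
- 5 is silylated (TBSCl, imidazole, DMF) to 2,5-diallyl-3,4-bis(tert-butyldimethylsilyloxy)benzaldehyde F1.
- Commercial 2-bromo-4-hydroxybenzaldehyde is silylated in the same way to 2-bromo-4-(tert-butyldimethylsilyloxy)benzaldehyde F2 and methylenated (Ph3PCH3Br, KOtBu, THF, Wittig reaction) to (3-bromo-4-vinylphenoxy)(tert-butyl)dimethylsilane F3.
- Hydroboration of F3 with Et2BH should give [2-(2-bromo-4-(tert-butyldimethylsilyloxy)phenyl)ethyl]diethylborane F4, and boron–zinc exchange with Et2Zn the reagent bis[2-(2-bromo-4-(tert-butyldimethylsilyloxy)phenyl)ethyl]zinc F5.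
- One arm of F5 is added to F1 under Ti(OiPr)4 and catalytic 1,2-bis(trifluoromethanesulfonamido)cyclohexane (the 1R,2R ligand, chosen by analogy with simple aryl aldehydes, or its mirror image if needed). This ligand-controlled addition should give (1S)-1-[2,5-diallyl-3,4-bis(tert-butyldimethylsilyloxy)phenyl]-3-[2-bromo-4-(tert-butyldimethylsilyloxy)phenyl]propan-1-ol F6.
- Intramolecular C–O cross-coupling (Pd(OAc)2, 2-(di-tert-butylphosphino)-1,1'-binaphthyl, Cs2CO3, toluene, 70 °C) closes the pyran ring with retention at C2 to (2S)-2-[2,5-diallyl-3,4-bis(tert-butyldimethylsilyloxy)phenyl]-7-(tert-butyldimethylsilyloxy)chroman F7.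
- Cross-metathesis with 13 as in step 6 should give (2S)-2-[3,4-bis(tert-butyldimethylsilyloxy)-2,5-bis(3-methylbut-2-enyl)phenyl]-7-(tert-butyldimethylsilyloxy)chroman F8.
- Buffered fluoride (Bu4NF, AcOH, THF, 0 °C) removes the three silyl groups to give 15.

Step 2. What may go wrong: thermal degradation of the free catechol aldehyde at the temperature the second sigmatropic shift needs, or an incomplete second shift. The fallback introduces the formyl group only after both shifts, sets out from 2 and comes back at 5. Commercial catechol is alkylated with 2 (K2CO3, acetone) to 1,2-bis(allyloxy)benzene F9, which rearranges neat at 190 °C to 3,6-diallylbenzene-1,2-diol F10. Duff formylation (hexamethylenetetramine, AcOH, 100 °C; aq. HCl) can only occur para to a hydroxyl at one of the two equivalent free positions, because both ortho positions are blocked, and should give 5.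

Step 7. What may go wrong: air oxidation of the catecholate and base-induced opening of the C2–O bond through a ring B quinone methide (loss of configuration) while free phenoxides sit in protic base. The fallback replaces solvolysis by hydride reduction, sets out from 14 and comes back at 15. DIBAL-H (CH2Cl2, −78 °C, then Rochelle salt) reduces the two acetyl groups to ethanol and releases the phenols from aluminium phenoxides on neutral work-up; no new compound arises (F0).

**Further compounds**

F1 | step 5 | 2,5-diallyl-3,4-bis(tert-butyldimethylsilyloxy)benzaldehyde | C=CCc1cc(C=O)c(CC=C)c(O[Si](C)(C)C(C)(C)C)c1O[Si](C)(C)C(C)(C)C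
F2 | step 5 | 2-bromo-4-(tert-butyldimethylsilyloxy)benzaldehyde | O=Cc1ccc(O[Si](C)(C)C(C)(C)C)cc1Br
F3 | step 5 | (3-bromo-4-vinylphenoxy)(tert-butyl)dimethylsilane | C=Cc1ccc(O[Si](C)(C)C(C)(C)C)cc1Br
F4 | step 5 | [2-(2-bromo-4-(tert-butyldimethylsilyloxy)phenyl)ethyl]diethylborane | CCB(CC)CCc1ccc(O[Si](C)(C)C(C)(C)C)cc1Br
F5 | step 5 | bis[2-(2-bromo-4-(tert-butyldimethylsilyloxy)phenyl)ethyl]zinc | Brc1cc(O[Si](C)(C)C(C)(C)C)ccc1CC[Zn]CCc1ccc(O[Si](C)(C)C(C)(C)C)cc1Br
F6 | step 5 | (1S)-1-[2,5-diallyl-3,4-bis(tert-butyldimethylsilyloxy)phenyl]-3-[2-bromo-4-(tert-butyldimethylsilyloxy)phenyl]propan-1-ol | C=CCc1cc([C@@H](O)CCc2ccc(O[Si](C)(C)C(C)(C)C)cc2Br)c(CC=C)c(O[Si](C)(C)C(C)(C)C)c1O[Si](C)(C)C(C)(C)C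
F7 | step 5 | (2S)-2-[2,5-diallyl-3,4-bis(tert-butyldimethylsilyloxy)phenyl]-7-(tert-butyldimethylsilyloxy)chroman | C=CCc1cc([C@@H]2CCc3ccc(O[Si](C)(C)C(C)(C)C)cc3O2)c(CC=C)c(O[Si](C)(C)C(C)(C)C)c1O[Si](C)(C)C(C)(C)C
F8 | step 5 | (2S)-2-[3,4-bis(tert-butyldimethylsilyloxy)-2,5-bis(3-methylbut-2-enyl)phenyl]-7-(tert-butyldimethylsilyloxy)chroman | CC(C)=CCc1cc([C@@H]2CCc3ccc(O[Si](C)(C)C(C)(C)C)cc3O2)c(CC=C(C)C)c(O[Si](C)(C)C(C)(C)C)c1O[Si](C)(C)C(C)(C)C
F9 | step 2 | 1,2-bis(allyloxy)benzene | C=CCOc1ccccc1OCC=C
F10 | step 2 | 3,6-diallylbenzene-1,2-diol | C=CCc1ccc(CC=C)c(O)c1O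
F0 | step 7 | none | none
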